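- E, L, X and D together stay at the racemate charged, so X + D is the conversion, the product excess is the gap g = X − D divided by it, and g is what you follow.

the same everywhere: E 0.80 M; L 0.80 M
- Tuesday's: J 3 equiv; Q 1.2 mol%; run made earlier
- Friday's: J 3 equiv; Q 5.1 mol%; run made earlier
- ochre: J 3.00 equiv; Q 1.1 mol%; time 25 h
- violet: J 3.00 equiv; Q 4 mol%; time 25 h

| run | time / h | X / % | D / % |
|---|---|---|---|
| Tuesday's | 2.00 | 7.0 | 0.9 |
| Tuesday's | 6.00 | 14.0 | 6.0 |
| Tuesday's | 12.0 | 20.2 | 11.4 |
| Tuesday's | 20.0 | 24.5 | 17.4 |
| Tuesday's | 25.0 | 25.2 | 17.8 |
| Friday's | 5.00 | 33.9 | 18.3 |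
| Friday's | 10.0 | 38.7 | 26.6 |
| Friday's | 15.0 | 39.9 | 32.6 |
| Friday's | 20.0 | 40.7 | 36.8 |
| Friday's | 25.0 | 41.4 | 38.9 |

(scatter of a reading: 1 percentage point)
- which one finishes higher in excess of X over D in the product ("neither" within 2 percentage points) (ochre / violet / neither)
- excess of X over D in the product at the end, ochre
- excess of X over D in the product at the end, violet
- Q is single-handed; E and L are mirror images of each other, charged as a racemate, each of them at the stated concentration
- an excess is the difference of the two amounts in percent of their sum
- an excess is below zero if the other one leads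

- In Tuesday's run g stays about level, 8.8 percentage points at 12.0 h and 7.4 points at 25.0 h. I read that as E outrunning L (kinetic resolution) feeding g while something erodes it.
- In Friday's run g falls from 16 points to 2.5 points in 20.0 h. That reads as 7.57 h for the gap half-life t_g, the time in which g halves once the feed has faded.
- For ochre, as a rough estimate, I scale Tuesday's g by loading and keep Tuesday's conversion, which gives 15.8 %.
- For violet, take two extremes. If g follows Q·t, loading times time, violet sits on Friday's curve at 19.6 h. The 20.0 h reading gives a first answer of 5.03 %, and going round once, sliding back by t_g, gives 5.22 %.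
- If g follows the clock, violet takes Friday's 25.0 h gap over that same conversion, which gives 3.23 %. I take neither extreme as it stands, so I expect violet between the two, and ochre higher.
- The forecast names ochre, with 18 % for ochre and 6 % for violet, since “More catalyst takes the run further along this path”. Both its figures stand above mine.

    J + Q + E → Q + X (k = 3.40 L² mol⁻² h⁻¹)
    J + Q + L → Q + D (k = 1.10 L² mol⁻² h⁻¹)
    X ⇌ D (k = 0.0300 h⁻¹)
    Q ⇌ Z (K = 2.30, k = 0.0130 h⁻¹)
    2 J → G (k = 0.00730 L mol⁻¹ h⁻¹)

- The flask gives 14.8 % for ochre and 4.65 % for violet, so ochre leads by 10 points, as the forecast said. Ochre lands below my figure, and violet inside my band. In the scheme X ⇌ D carries no Q, while the steps that make X and D do. A neighbour of ochre charged with 4.4 mol% of Q sits by Q·t at 21.6 h on Friday's curve. Sliding forward by t_g gives an upper end of 4.36 %, the clock extreme stays 3.23 %, and that flask gives 3.86 %.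

The numbers in the tables stem from a simulated flask for substances that don't exist, noise included.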